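The numbers in the tables are simulated from invented constants; noise was put on by code.

What will the flask hold at its reading, and which change pays? Let us work it out at the board.

| flask | solid substrate | remark | time |
|---|---|---|---|
| larch | 0.20 M | run made earlier |  |
| elm | 0.30 M | run made earlier |  |
| flask | 0.40 M |  | 30 min |

| run | time / min | product / % | solid substrate / % |
|---|---|---|---|
| larch | 8.00 | 0 | 63 |
| larch | 15.0 | 8 | 39 |
| larch | 20.0 | 15 | 24 |
| larch | 30.0 | 27 | 0 |
| larch | 40.0 | 47 | 0 |
| elm | 3.00 | 2 | 91 |
| elm | 5.00 | 0 | 85 |
| elm | 10.0 | 1 | 72 |
| elm | 20.0 | 8 | 50 |
| elm | 40.0 | 32 | 11 |

(standard deviation of a reading: 1.5 percentage points)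

- solid, in amounts per volume of the solution: solid substrate
- on the list of suspects stand: intermediate -> product; solid substrate <-> starting material; starting material -> intermediate
- at the start none of the solid substrate is in solution

- amount of product at 30 min, in percent of the solid substrate charged
- the change that raises the amount of product at 30 min, in percent of the solid substrate charged most ("none" if none brings more than 2 percentage points) (amber / blue / none)
- amount of product at 30 min, in percent of the solid substrate charged, after blue

- amber: doubling the dissolution coefficient of the solid substrate, all else as stated
- blue: doubling the solubility of the solid substrate, all else as stated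

Should we compare the runs in percent? No, the charges differ, so convert to molar terms. By 20.0 min the larch run has lost 0.152 M of solid substrate and the elm run 0.150 M, practically the same. At 40.0 min, c(product) reads 0.0940 M in larch and 0.0960 M in elm, level again despite the different charges.

What do I carry, then? The molar mark, the c(product) read from one run at a given time and divided by another flask's charge: larch at 30.0 min gives 0.0540 M.

But larch reads 0 % solid then, so may its mark serve a flask that still holds solid? At 40.0 min, larch with 0 % solid and elm with 11 % stood level in product, so I accept it.

And the flask? Halfway between the elm readings at 20.0 min and 40.0 min, I expect the flask to show a loss of about 0.209 M by 30 min, less than its charge. The mark then gives 13.5 %.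

And blue? Doubled solubility lifts the whole dissolved curve, so I double the mark to 27.0 %. The doubled loss, 0.418 M, roughly equals the charge, so the solid lasts nearly to the reading. Amber, which doubles the dissolution coefficient, quickens the early pace under the same solubility, and I judge that worth less than doubling the mark, so I choose blue.

The forecast says 14 %, blue and 27 %, since “Doubling solubility doubles the whole linear system”.

The flask gives 14.1 % at 30 min, with 47.6 % still solid. Blue gives 28.2 %, a gain of 14 percentage points, more than the 8.6 points from amber, so the best change is blue.

    intermediate → product (k = 0.00143 s⁻¹)
    solid substrate ⇌ starting material, rate k2*(cs2 - [starting material]) while solid is left; crystals form when [starting material] > cs2 (solubility = 0.240 M, k = 7.08 × 10⁻⁴ s⁻¹)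
    starting material → intermediate (k = 7.42 × 10⁻⁴ s⁻¹)

Now take the same flask charged with 0.16 M, and the mark gives 33.7 % of that smaller charge. That neighbour holds 0 % solid at 30 min, and its product stands at 34.2 %, which is 0.0547 M.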